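## Retrosynthetic overview

1. Target 24 ← LiAlH4 opening of the eight-membered (Z)-allylic lactone 23; both CH2OH groups come from this one lactone.
2. 23 ← C–O bond formation: zerovalent-palladium-catalysed ring-expanding 1,3-transposition of the tertiary allylic δ-lactone 21, which fixes the tetrasubstituted Z-olefin.
3. 21 ← isopropenyl addition/lactonisation of keto ester 18 ← conjugate methylation/Michael trapping of enone 15 (sets the quaternary carbon and its neighbour) ← enone 4 + trienyl bromide 12.
4. 4 ← propanal + methyl vinyl ketone (organocatalytic Michael addition, aldol condensation); 12 ← (S)-citronellal-derived alkyne 7 + dibromide 10 (allyl–alkenyl coupling).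
5. Ring order: the cyclohexane is closed first (step 2); the δ-lactone (step 10) and the eight-membered lactone (step 11) are temporary and opened in step 12.

Assumption: (S)-citronellal of ≥97% ee is bought. Ring atoms of the target are called C1 (quaternary), C2 (CH–CH3), C3, C4, C5 (alkylidene carbon) and C6 (CH carrying the hydroxypropyl chain); "trienyl" = (3E,6E,8S)-4,8,12-trimethyltrideca-3,6,11-trien-1-yl.

## Route

Step 1
Reactants: 1 propanal; 2 methyl vinyl ketone
Product: 3 (2R)-2-methyl-5-oxohexanal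
Conditions: (S)-2-[methoxy(diphenyl)methyl]pyrrolidine (5 mol %), ethyl 3,4-dihydroxybenzoate (20 mol %), neat, 4 °C
Reagents that add atoms: none
Why: Enamine-mediated organocatalytic Michael addition; the (S)-diarylprolinol ether shields one enamine face, so the stereocenter (future ring C2) is formed 2R by analogy with related aldehyde Michael additions (the enantiomeric catalyst is used if the sense proves opposite).

Step 2
Reactants: 3 (2R)-2-methyl-5-oxohexanal
Product: 4 (4R)-4-methylcyclohex-2-en-1-one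
Conditions: KOH (aq), n-Bu4NOH (cat.), Et2O/THF, reflux, short reaction time
Reagents that add atoms: none
Why: Intramolecular aldol condensation of the methyl ketone onto the aldehyde closes the cyclohexenone; the stereocenter becomes the γ-carbon and is carried through, with the short reaction time limiting epimerisation before closure.

Step 3
Reactants: 5 (3S)-3,7-dimethyloct-6-enal [(S)-citronellal]
Product: 7 (3S)-3,7-dimethyloct-6-en-1-yne, via alkenyl nonaflate 6 (not isolated)
Conditions: C4F9SO2F, phosphazene base P2-Et, DMF, −20 °C → rt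
Reagents that add atoms: none
Why: One-pot enolate O-sulfonylation and E2 elimination converts CH2–CHO into C≡CH without changing the carbon count; the β-stereocenter is not acidic and is untouched.

Step 4
Reactants: 8 5-bromo-2-methylpent-2-ene
Product: 9 (2E)-5-bromo-2-methylpent-2-en-1-ol
Conditions: SeO2 (0.3 equiv), t-BuOOH, CH2Cl2, rt
Reagents that add atoms: tert-butyl hydroperoxide, CC(C)(C)OO (oxygen atom, relayed by catalytic SeO2, O=[Se]=O)
Why: SeO2/t-BuOOH allylic oxidation (ene reaction, then [2,3]-sigmatropic shift) hydroxylates only the (E)-methyl group, which fixes the E geometry of the future trisubstituted side-chain olefin.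

Step 5
Reactants: 9 (2E)-5-bromo-2-methylpent-2-en-1-ol
Product: 10 (2E)-1,5-dibromo-2-methylpent-2-ene
Conditions: PBr3, Et2O, 0 °C
Reagents that add atoms: phosphorus tribromide, BrP(Br)Br
Why: SN2 bromination of the primary allylic alcohol through its bromophosphite proceeds without allylic transposition or loss of olefin geometry.

Step 6
Reactants: 7 (3S)-3,7-dimethyloct-6-en-1-yne; 10 (2E)-1,5-dibromo-2-methylpent-2-ene
Product: 12 (3E,6E,8S)-1-bromo-4,8,12-trimethyltrideca-3,6,11-triene, via alkenylalane 11 (not isolated)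
Conditions: i-Bu2AlH, hexane, 50 °C; then 10, Pd(PPh3)4 (5 mol %), THF, 0 °C → rt
Reagents that add atoms: none
Why: syn-Hydroalumination gives the (E)-alkenylalane, and Negishi allyl–alkenyl cross-coupling joins it to the primary allylic terminus with retention of both olefin geometries; the homoallylic C–Br bond does not add to zerovalent palladium.

Step 7
Reactants: 12 (3E,6E,8S)-1-bromo-4,8,12-trimethyltrideca-3,6,11-triene; 4 (4R)-4-methylcyclohex-2-en-1-one
Product: 14 trimethyl{[(3S,4R)-4-methyl-3-trienylcyclohex-1-en-1-yl]oxy}silane, via Grignard reagent 13 (not isolated)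
Conditions: Mg, THF; then 4, CuBr·SMe2 (10 mol %), Me3SiCl, DMPU, THF, −78 °C; Et3N
Reagents that add atoms: chlorotrimethylsilane, C[Si](C)(C)Cl
Why: Copper-catalysed conjugate addition of the Grignard reagent, accelerated and trapped by Me3SiCl, gives the regiodefined silyl enol ether; addition is trans to the methyl group, but this centre is erased in step 8.

Step 8
Reactants: 14 trimethyl{[(3S,4R)-4-methyl-3-trienylcyclohex-1-en-1-yl]oxy}silane
Product: 15 (4R)-4-methyl-3-trienylcyclohex-2-en-1-one
Conditions: Pd(OAc)2 (1.05 equiv), MeCN, rt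
Reagents that add atoms: none
Why: Saegusa–Ito oxidation: the palladium enolate undergoes syn β-hydride elimination towards the chain-bearing carbon and regenerates the enone, now β-substituted; the γ-stereocenter (C2) is untouched.

Step 9
Reactants: 15 (4R)-4-methyl-3-trienylcyclohex-2-en-1-one; 16 methyl acrylate
Product: 18 methyl 3-[(1S,2R,3R)-2,3-dimethyl-6-oxo-2-trienylcyclohexyl]propanoate, via lithium enolate 17 (not isolated)
Conditions: Me2CuLi (from MeLi, CuI), Et2O, 0 °C; then 16 (1.05 equiv), THF, −78 °C; AcOH, −78 °C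
Reagents that add atoms: lithium dimethylcuprate, [Li+].C[Cu-]C
Why: Tandem cuprate 1,4-addition–Michael reaction: methyl adds axially anti to the pseudoaxial γ-methyl (quaternary C1, CH3 trans to the C2 methyl), and the regiospecific enolate then adds to the acrylate by axial attack anti to the pseudoaxial trienyl chain, on the face free of a syn-axial methyl (C6, new chain cis to the quaternary methyl).

Step 10
Reactants: 18 methyl 3-[(1S,2R,3R)-2,3-dimethyl-6-oxo-2-trienylcyclohexyl]propanoate; 19 isopropenylmagnesium bromide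
Product: 21 (4aS,5R,6R,8aR)-5,6-dimethyl-8a-(prop-1-en-2-yl)-5-trienyloctahydro-2H-chromen-2-one, via magnesium alkoxide 20 (not isolated)
Conditions: CeCl3 (1.5 equiv), THF, −78 °C → rt
Reagents that add atoms: none
Why: CeCl3-promoted Grignard 1,2-addition suppresses enolisation of the hindered ketone; attack anti to the C6 substituent puts the alkoxide cis to the ester chain, which lactonises, and the new carbinol centre is erased in step 11.

Step 11
Reactants: 21 (4aS,5R,6R,8aR)-5,6-dimethyl-8a-(prop-1-en-2-yl)-5-trienyloctahydro-2H-chromen-2-one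
Product: 23 (1Z,8S,9R,10R)-2,9,10-trimethyl-9-trienyl-4-oxabicyclo[6.4.0]dodec-1-en-5-one, via π-allylpalladium carboxylate zwitterion 22 (not isolated)
Conditions: Pd2(dba)3·CHCl3 (5 mol %), PPh3 (20 mol %), THF (0.005 M), 40 °C
Reagents that add atoms: none
Why: Proposed new method: zerovalent palladium ionises the tertiary allylic C–O bond of 21 (as in Tsuji–Trost chemistry of vinyl lactones) to zwitterion 22; return of the tethered carboxylate to the tertiary terminus only regenerates 21, whereas attack at the unhindered CH2 terminus forms the new C–O bond and the tetrasubstituted exocyclic olefin; because the carboxylate hangs from ring C6 it can reach that terminus only in the allyl rotamer with CH2 cis to C6, so the eight-membered ring enforces the Z geometry (an E-olefin cannot be spanned by eight atoms); the tetrasubstituted product olefin binds zerovalent palladium poorly and is not re-ionised, so the material drains into 23 under high dilution; closest known reactions are the palladium-catalysed 1,3-transposition of tertiary allylic esters to primary ones and medium-ring closures through π-allylpalladium intermediates.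

Step 12
Reactants: 23 (1Z,8S,9R,10R)-2,9,10-trimethyl-9-trienyl-4-oxabicyclo[6.4.0]dodec-1-en-5-one
Product: 24 3-[(1S,2R,3R,6Z)-6-(1-hydroxypropan-2-ylidene)-2,3-dimethyl-2-trienylcyclohexyl]propan-1-ol (target, CNP0327981.1)
Conditions: LiAlH4, THF, 0 °C
Reagents that add atoms: none
Why: Hydride reduction of the lactone liberates both primary alcohols at once; isolated olefins and the allylic C–O bond are inert to LiAlH4 at 0 °C, so no stereocenter or olefin geometry changes.

## Compound list

1 | propanal | CCC=O | starting material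
2 | methyl vinyl ketone | CC(=O)C=C | starting material
3 | (2R)-2-methyl-5-oxohexanal | O=C[C@H](C)CCC(C)=O | intermediate
4 | (4R)-4-methylcyclohex-2-en-1-one | O=C1C=C[C@H](C)CC1 | intermediate
5 | (3S)-3,7-dimethyloct-6-enal, (S)-citronellal | O=CC[C@@H](C)CCC=C(C)C | starting material
6 | (3S)-3,7-dimethylocta-1,6-dien-1-yl nonafluorobutane-1-sulfonate (E/Z mixture) | FC(F)(F)C(F)(F)C(F)(F)C(F)(F)S(=O)(=O)OC=C[C@@H](C)CCC=C(C)C | intermediate (not isolated)
7 | (3S)-3,7-dimethyloct-6-en-1-yne | C#C[C@@H](C)CCC=C(C)C | intermediate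
8 | 5-bromo-2-methylpent-2-ene | CC(C)=CCCBr | starting material
9 | (2E)-5-bromo-2-methylpent-2-en-1-ol | OC/C(C)=C/CCBr | intermediate
10 | (2E)-1,5-dibromo-2-methylpent-2-ene | BrC/C(C)=C/CCBr | intermediate
11 | [(1E,3S)-3,7-dimethylocta-1,6-dien-1-yl]bis(2-methylpropyl)alane | CC(C)C[Al](CC(C)C)/C=C/[C@@H](C)CCC=C(C)C | intermediate (not isolated)
12 | (3E,6E,8S)-1-bromo-4,8,12-trimethyltrideca-3,6,11-triene | BrCC/C=C(C)/C/C=C/[C@@H](C)CCC=C(C)C | intermediate
13 | [(3E,6E,8S)-4,8,12-trimethyltrideca-3,6,11-trien-1-yl]magnesium bromide | Br[Mg]CC/C=C(C)/C/C=C/[C@@H](C)CCC=C(C)C | intermediate (not isolated)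
14 | trimethyl{[(3S,4R)-4-methyl-3-trienylcyclohex-1-en-1-yl]oxy}silane | C[Si](C)(C)OC1=C[C@@H](CC/C=C(C)/C/C=C/[C@@H](C)CCC=C(C)C)[C@H](C)CC1 | intermediate
15 | (4R)-4-methyl-3-trienylcyclohex-2-en-1-one | O=C1C=C(CC/C=C(C)/C/C=C/[C@@H](C)CCC=C(C)C)[C@H](C)CC1 | intermediate
16 | methyl acrylate | C=CC(=O)OC | starting material
17 | lithium (3R,4R)-3,4-dimethyl-3-trienylcyclohex-1-en-1-olate | [Li]OC1=C[C@](C)(CC/C=C(C)/C/C=C/[C@@H](C)CCC=C(C)C)[C@H](C)CC1 | intermediate (not isolated)
18 | methyl 3-[(1S,2R,3R)-2,3-dimethyl-6-oxo-2-trienylcyclohexyl]propanoate | O=C1CC[C@@H](C)[C@@](C)(CC/C=C(C)/C/C=C/[C@@H](C)CCC=C(C)C)[C@@H]1CCC(=O)OC | intermediate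
19 | isopropenylmagnesium bromide | C=C(C)[Mg]Br | starting material
20 | bromomagnesium alkoxide of methyl 3-[(1S,2R,3R,6R)-6-hydroxy-2,3-dimethyl-6-(prop-1-en-2-yl)-2-trienylcyclohexyl]propanoate | C=C(C)[C@@]1(O[Mg]Br)CC[C@@H](C)[C@@](C)(CC/C=C(C)/C/C=C/[C@@H](C)CCC=C(C)C)[C@@H]1CCC(=O)OC | intermediate (not isolated)
21 | (4aS,5R,6R,8aR)-5,6-dimethyl-8a-(prop-1-en-2-yl)-5-trienyloctahydro-2H-chromen-2-one | C=C(C)[C@@]12CC[C@@H](C)[C@@](C)(CC/C=C(C)/C/C=C/[C@@H](C)CCC=C(C)C)[C@@H]1CCC(=O)O2 | intermediate
22 | π-allylbis(triphenylphosphine)palladium carboxylate zwitterion (drawn as the σ-allyl form; allyl geometry fluxional) | CC(C[Pd+](P(c1ccccc1)(c1ccccc1)c1ccccc1)P(c1ccccc1)(c1ccccc1)c1ccccc1)=C1CC[C@@H](C)[C@@](C)(CC/C=C(C)/C/C=C/[C@@H](C)CCC=C(C)C)[C@@H]1CCC([O-])=O | intermediate (not isolated)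
23 | (1Z,8S,9R,10R)-2,9,10-trimethyl-9-trienyl-4-oxabicyclo[6.4.0]dodec-1-en-5-one | C/C1=C2\CC[C@@H](C)[C@@](C)(CC/C=C(C)/C/C=C/[C@@H](C)CCC=C(C)C)[C@@H]2CCC(=O)OC1 | intermediate
24 | 3-[(1S,2R,3R,6Z)-6-(1-hydroxypropan-2-ylidene)-2,3-dimethyl-2-[(3E,6E,8S)-4,8,12-trimethyltrideca-3,6,11-trien-1-yl]cyclohexyl]propan-1-ol | CC(C)=CCC[C@H](C)/C=C/C/C(C)=C/CC[C@]1(C)[C@H](C)CC/C(=C(\C)CO)[C@H]1CCCO | target

## Step count and risks

Total: 12 steps. Longest linear sequence: 9 steps (8 → 24, steps 4–12).

**Step 11 (proposed new ring-expanding transposition).** Likely failure modes are loss of a proton from zwitterion 22 to give dienes, intermolecular O-allylation (dimers), or an equilibrium that stays on the side of 21. The fallback sets out from 21 and comes back at 24, using known chemistry. LiAlH4 opens the lactone to the diol F6 (tertiary allylic alcohol plus primary alcohol). TBSCl/imidazole silylates only the primary hydroxyl to give the silyl ether F7, which prevents cyclic ether formation in the next operation. Ph3SiOReO3 (2 mol %, Et2O, 0 °C) then effects the perrhenate [3,3] allylic alcohol transposition, giving the Z-allylic alcohol F8 together with its E isomer F9 (about 1:1 expected). The two are separated on AgNO3-impregnated silica, F9 is re-equilibrated with the same catalyst, and TBAF converts F8 into 24.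

**Step 9 (tandem cuprate addition–Michael reaction).** Likely failure modes are acrylate oligomerisation, proton transfer with epimerisation at C6, or modest facial selectivity. The fallback sets out from 15 and comes back at 18. Enolate 17 is generated as before and quenched with allyl iodide/HMPA (classical three-component coupling, same axial-attack selectivity) to give the allyl ketone F1. 9-BBN hydroborates only the monosubstituted olefin to give the borane F2, and NaOH/H2O2 gives the hydroxy ketone F3. TEMPO/PhI(OAc)2 in aqueous MeCN oxidises F3 to the keto acid F4, and Me3SiCHN2/MeOH returns 18.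

**Step 10 (isopropenyl addition to the hindered ketone and lactonisation).** Likely failure modes are enolisation, competing attack on the ester, or an adduct that does not lactonise. The fallback sets out from 18 and comes back at 21. LiOH saponifies 18 to the keto acid F4, whose lithium carboxylate is inert to nucleophiles. Isopropenyllithium (2-bromopropene, t-BuLi; 2.5 equiv) with CeCl3 then adds only to the ketone to give the hydroxy acid F5, which is closed separately to 21 with 2,4,6-trichlorobenzoyl chloride/Et3N/DMAP.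

## Further compounds

F1 | step 9 | (2S,3R,4R)-3,4-dimethyl-2-(prop-2-en-1-yl)-3-trienylcyclohexan-1-one | O=C1CC[C@@H](C)[C@@](C)(CC/C=C(C)/C/C=C/[C@@H](C)CCC=C(C)C)[C@@H]1CC=C
F2 | step 9 | (2S,3R,4R)-2-[3-(9-borabicyclo[3.3.1]nonan-9-yl)propyl]-3,4-dimethyl-3-trienylcyclohexan-1-one | O=C1CC[C@@H](C)[C@@](C)(CC/C=C(C)/C/C=C/[C@@H](C)CCC=C(C)C)[C@@H]1CCCB1C2CCCC1CCC2
F3 | step 9 | (2S,3R,4R)-2-(3-hydroxypropyl)-3,4-dimethyl-3-trienylcyclohexan-1-one | O=C1CC[C@@H](C)[C@@](C)(CC/C=C(C)/C/C=C/[C@@H](C)CCC=C(C)C)[C@@H]1CCCO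
F4 | step 9 | 3-[(1S,2R,3R)-2,3-dimethyl-6-oxo-2-trienylcyclohexyl]propanoic acid | O=C1CC[C@@H](C)[C@@](C)(CC/C=C(C)/C/C=C/[C@@H](C)CCC=C(C)C)[C@@H]1CCC(=O)O
F5 | step 10 | 3-[(1S,2R,3R,6R)-6-hydroxy-2,3-dimethyl-6-(prop-1-en-2-yl)-2-trienylcyclohexyl]propanoic acid | C=C(C)[C@@]1(O)CC[C@@H](C)[C@@](C)(CC/C=C(C)/C/C=C/[C@@H](C)CCC=C(C)C)[C@@H]1CCC(=O)O
F6 | step 11 | (1R,2S,3R,4R)-2-(3-hydroxypropyl)-3,4-dimethyl-1-(prop-1-en-2-yl)-3-trienylcyclohexan-1-ol | C=C(C)[C@@]1(O)CC[C@@H](C)[C@@](C)(CC/C=C(C)/C/C=C/[C@@H](C)CCC=C(C)C)[C@@H]1CCCO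
F7 | step 11 | (1R,2S,3R,4R)-2-{3-[(tert-butyldimethylsilyl)oxy]propyl}-3,4-dimethyl-1-(prop-1-en-2-yl)-3-trienylcyclohexan-1-ol | C=C(C)[C@@]1(O)CC[C@@H](C)[C@@](C)(CC/C=C(C)/C/C=C/[C@@H](C)CCC=C(C)C)[C@@H]1CCCO[Si](C)(C)C(C)(C)C
F8 | step 11 | (2Z)-2-[(2S,3R,4R)-2-{3-[(tert-butyldimethylsilyl)oxy]propyl}-3,4-dimethyl-3-trienylcyclohexylidene]propan-1-ol | OC/C(C)=C1/CC[C@@H](C)[C@@](C)(CC/C=C(C)/C/C=C/[C@@H](C)CCC=C(C)C)[C@@H]1CCCO[Si](C)(C)C(C)(C)C
F9 | step 11 | (2E)-2-[(2S,3R,4R)-2-{3-[(tert-butyldimethylsilyl)oxy]propyl}-3,4-dimethyl-3-trienylcyclohexylidene]propan-1-ol | OC/C(C)=C1\CC[C@@H](C)[C@@](C)(CC/C=C(C)/C/C=C/[C@@H](C)CCC=C(C)C)[C@@H]1CCCO[Si](C)(C)C(C)(C)C
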